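(The data stem from a simulated flask from invented constants; the scatter is artificial.)

Blue and amber, both at 90 °C, level off with substrate standing: amber's product moves from 35.4 % at 80.0 s to 35.6 % at 120 s, with 47.8 % of the substrate left.

| flask | substrate | reagent | precatalyst | temperature | remark | time |
|---|---|---|---|---|---|---|
| red | 5 mM | 5 mM | 0.75 mM | 75 °C | run made earlier |  |
| blue | 3.4 mM | 5 mM | 0.75 mM | 90 °C | run made earlier |  |
| ochre | 7.5 mM | 5 mM | 0.75 mM | 75 °C | run made earlier |  |
| amber | 5 mM | 5 mM | 1.1 mM | 90 °C | run made earlier |  |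
| eta | 5.0 mM (fed, over 30 s) | 5.00 mM | 0.75 mM | 90 °C | all else is in the flask from the start; the feed brings no volume worth counting | 2.5 min |
| delta | 5.0 mM | 5.00 mM (fed, over 30 s) | 0.75 mM | 90 °C | all else is in the flask from the start; the feed brings no volume worth counting | 2.5 min |
| alpha | 5.0 mM | 5.00 mM | 0.75 mM | 90 °C | everything together at the start | 2.5 min |
| gamma | 5.0 mM (fed, over 30 s) | 5.00 mM | 0.75 mM |  | the addition at 50 °C, then warmed to 90 °C; the feed brings no volume worth counting | 2.5 min |

red run (percent of the substrate charged)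

| time / min | product / % | substrate / % |
|---|---|---|
| 0.417 | 10.2 | 88.2 |
| 0.833 | 22.3 | 72.7 |
| 1.33 | 32.0 | 58.7 |
| 2.00 | 39.1 | 50.3 |
| 3.00 | 45.3 | 43.3 |

blue run (percent of the substrate charged)

| time / s | product / % | substrate / % |
|---|---|---|
| 10.0 | 9.8 | 85.2 |
| 15.0 | 15.1 | 76.4 |
| 20.0 | 19.9 | 70.5 |
| 30.0 | 26.4 | 60.2 |
| 50.0 | 34.4 | 51.4 |
| 80.0 | 39.0 | 46.1 |
| 120 | 41.5 | 44.9 |

ochre run (percent of the substrate charged)

| time / min | product / % | substrate / % |
|---|---|---|
| 0.500 | 11.4 | 86.0 |
| 1.00 | 23.5 | 71.2 |
| 2.00 | 36.0 | 57.0 |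
| 3.00 | 40.3 | 52.4 |
| 4.00 | 41.1 | 50.5 |

amber run (percent of the substrate charged)

| time / s | product / % | substrate / % |
|---|---|---|
| 10.0 | 11.2 | 81.8 |
| 30.0 | 27.1 | 57.5 |
| 60.0 | 34.4 | 49.2 |
| 80.0 | 35.4 | 46.6 |
| 120 | 35.6 | 47.8 |

(readings scatter by 0.5 percentage points)

* which flask leads in amount of product, in percent of the substrate charged ("all alike" within 1.5 percentage points) (eta / delta / alpha / gamma / all alike)
* how much product is there at the end, in percent of the substrate charged: eta
* how much product is there at the end, in percent of the substrate charged: delta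
* how much product is there at the end, in percent of the substrate charged: alpha
* how much product is there at the end, in percent of the substrate charged: gamma



I read each stop as a balance, an apparent equilibrium between substrate, reagent and product. Reagent isn't read, so I write its balance: c(reagent) is the charge less c(product) less what the catalyst holds. The substrate missing from substrate plus product is 0.462 mM in blue and 0.830 mM in amber, and I guess that half of it carries reagent. Then c(product)/(c(substrate)·c(reagent)) reads 275 L mol⁻¹ in blue and 266 L mol⁻¹ in amber. Their mean, 270 L mol⁻¹, is my stall quotient, that ratio taken at the stop.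

For alpha I scale amber's held amount to 0.566 mM, and solving the quotient gives 1.91 mM of product, or 38.2 % of the substrate. The flasks run 2.5 min, longer than blue's record of 120 s, so I expect a feed of 30 s to leave that end in place. Gamma's warm stretch of 120 s about equals blue's record, so I expect gamma there too.

The forecast differs: it names eta as leader, with 39 % for eta, 29 % for delta, 34 % for alpha and 34 % for gamma, reading the stall as “so the catalyst dies”.

The flasks give 38.7 % for eta, 38.8 % for delta, 38.8 % for alpha and 38.4 % for gamma: all alike within 1.5 percentage points, with delta 9.8 points above the forecast.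

    substrate + free catalyst ⇌ catalyst intermediate A (K = 780 L mol⁻¹, k = 60.0 L mol⁻¹ s⁻¹, Ea = 53.0 kJ mol⁻¹, ΔH = 4.00 kJ mol⁻¹)
    reagent + catalyst intermediate A ⇌ catalyst intermediate B (K = 260 L mol⁻¹, k = 820 L mol⁻¹ s⁻¹, Ea = 49.0 kJ mol⁻¹, ΔH = −13.0 kJ mol⁻¹)
    catalyst intermediate B ⇌ free catalyst + product (K = 0.00140 M, k = 120 s⁻¹, Ea = 79.0 kJ mol⁻¹, ΔH = −37.0 kJ mol⁻¹)
    precatalyst → free catalyst (k = 0.150 s⁻¹, Ea = 106 kJ mol⁻¹)
    (constants at 90 °C)

In eta, half of the turnover up to the asked time of catalyst intermediate B into free catalyst and product is done by 0.536 min, far earlier than the asked 2.5 min, and at 25.0 min eta's product stands at 39.2 %. At the asked time eta holds 38.7 % product, 49.8 % substrate and 56.4 % of its reagent, a stall quotient of 276 L mol⁻¹ against my 270 L mol⁻¹. A neighbour of eta charged with 2.0 mM of substrate ends with 41.9 % product, 37.8 % substrate and 79.1 % of its reagent, a stall quotient of 280 L mol⁻¹.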